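Assumption: atom labels follow briarane numbering (C1 quaternary ring-fusion carbon, C15 its methyl, C16 the methylene on C5, C17/C18 the lactone CH and its methyl, C19 the lactone carbonyl, C20 the methyl on C11). The chloroperoxidase is taken to be the fungal enzyme from Curvularia inaequalis, which tolerates organic co-solvent.

## Analysis of the target

The target is a briarane: cyclohexene ring A (C1, C10, C11, C12, C13, C14) is fused through C1–C10 to a ten-membered carbocycle (C1 to C10), which carries a γ-lactone (O, C19, C17, C8, C7) fused at C7–C8. It has ten stereocentres, (1S,2S,6S,7R,8R,9S,10S,11R,12R,17R). On ring A the C15 methyl, the C9 branch and the C20 methyl lie on one face, and C2 and the C12 acetate on the other. On the lactone the C18 methyl, the C8 hydroxyl and the C6 branch are mutually cis. The sensitive groups are the C6 chloride, which becomes allylic once C5=C16 exists (no base, no low-valent chromium or palladium after that point), three acetates, the free tertiary C8 alcohol β to the lactone carbonyl, and the Z-C3=C4/C5=C16 diene in a medium ring. The hard points are the crowded C8–C9–C10–C1 sequence, the C20 methyl cis to C15 (the outcome of a formyl-exo cycloaddition), the C12 oxygen on ring A, and closure of the ten-membered ring. The strategy rests on one feature: the lactone oxygen on C7 and the chlorine on C6 are vicinal and anti. That is what anti addition of chlorine and the C19 carboxylate across an (E)-C6=C7 alkene gives, with the allylic tertiary C8 alcohol steering the face.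

## Retrosynthetic reasoning

37 to 36. The ring is opened at C3=C4 by ring-closing metathesis. This is the one ring bond whose formation tolerates the allylic chloride, and a Z alkene is the natural geometry in a ten-membered ring. The forward reaction must engage only the two monosubstituted alkenes of 36.

36 to 31. The C5 carbon of the chlorolactone is at the alcohol level, so C4–C5 and C5=C16 are both cut. Forward, 31 is desilylated and oxidised to aldehyde 33, a vinyl nucleophile gives 34, oxidation gives vinyl ketone 35, and a non-basic titanium methylidene gives 36. Base is excluded because the C5 carbonyl is α-chloro and β-acyloxy.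

31 to 27. C2–C3 is cut to the C2 aldehyde (Felkin–Anh vinyl addition, 28). The C12 acetate is traced to the enone: hydride should enter from the open face and give the wrong epimer 30, so the acetate is introduced with inversion.

27 to 20 and 23. Ring A is cut at C10–C11 and C1–C14 ([4+2]). The E enal 20 fixes C15 cis to C9. An untethered diene would add anti to C8 and formyl-endo, which gives the wrong C10/C1 and the wrong C11. A temporary silicon bridge from O8 to the diene oxygen (25) brings the diene to the C8 face and allows only the formyl-exo arrangement.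

20 to 15 and 17. C9–C10 is cut (Nozaki–Hiyama–Kishi). The E iodide 17 carries the alkene geometry. The two faces of aldehyde 15 differ only by C7 against C17, so C9 is set by a chiral ligand on chromium.

15 to 13. C9 is unmasked from its silyl ether and oxidised (14, 15).

13 to 12. The key cut: C6–Cl and C7–O are removed together, which leaves the (E)-alkenoic acid 12. The forward step makes the lactone and two stereocentres at once on a small, early intermediate.

12 to 5 and 9. C7–C8 is cut. In the magnesium chelate of keto imide 5 the nucleophile enters anti to the C17 methyl, in the place hydride takes in chelation-controlled reductions. The required C8 configuration then follows only if the alkenyl group is the nucleophile and the oxymethyl group is already on the ketone; the reverse order would give the C8 epimer. A silyl ether at O9 avoids a competing five-ring chelate and removes a benzyl arene from the chlorination step.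

5 to 1 and 2. Aldol and oxidation; C17 comes from the auxiliary. Iodide 9 comes from 6 through 7, iodide 17 from 6, and enone 23 from 21.

## Alternatives that were turned down

Alternative 1: The disconnection is C6–C7, made by ring contraction. A C7 enolate of an eleven-membered cyclic allyl ether would undergo a [2,3]-sigmatropic shift to the ten-membered hydroxy ketone A1, forming C6–C7 and the C5=C16 methylene together. In its favour, the medium ring comes from a larger ether ring that is easier to close, and the diene appears without a separate methylenation. Against it, the migrating allyl terminus must carry chlorine as a geometrically pure chloroalkene, the enolate has a β-silyloxy group at C9 that can be lost, and the C6/C7 outcome depends on a transition state inside a medium ring that cannot be predicted simply. The lactone (C17, C19) and the C8 and C17 centres would still have to be built on the C8 ketone of A1, and the risky step comes late. On ring construction this route is stronger than the chosen one, which leaves a demanding metathesis to the end. The chosen route offers in exchange a decisive step that can be tested after six steps and that delivers lactone, chloride and two stereocentres at once.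

Alternative 2: The disconnection is C10–C11 and C1–C14 on a simple E 2-methyl enal, with a chiral boron Lewis acid and an alkoxy-silyloxy diene giving ring A aldehyde A2. In its favour, the quaternary C1 is set catalytically and early, and the reaction class is established for 2-methyl enals. Against it, A2 needs the C20 methyl cis to C9 and trans to the formyl group, which is the formyl-exo topology that open-chain dienes seldom follow. The C9 carbon of A2 would then have to be joined to a quaternary C8, and the C6 chloride and C7 oxygen remain unsolved. On absolute control of ring A it is at least as strong as the chosen route. The chosen route gets the exo topology from a tether and builds ring A onto a lactone that already holds C6, C7, C8 and C17.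

Alternative 3: The disconnection is C8–C17. A samarium-mediated Reformatsky-type aldol of a 2-bromopropanoate on O7 onto a C8 ketone would close the lactone and give A3, with both bromide epimers converging. In its favour, the tertiary alcohol and lactone form late and mildly, and delivery from O7 fixes the ring fusion. Against it, the ten-membered ring with the C8 ketone and C7 alcohol must exist first, and the C17 configuration depends on enolate geometry within a chelate. A3 still has a C5=C6 alkene, so the chlorine would have to come from a later allylic chlorination with transposition and with control at C6. On convergence at C17 it is as strong or stronger. The chosen route sets C17 by auxiliary and sets the chloride stereospecifically.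

Key step: step 7

## Route

Step 1
Reactants: 1 (R)-4-benzyl-3-propionyloxazolidin-2-one; 2 (tert-butyldimethylsilyloxy)acetaldehyde
Product: 4 (R)-4-benzyl-3-[(2R,3R)-4-(tert-butyldimethylsilyloxy)-3-hydroxy-2-methylbutanoyl]oxazolidin-2-one, via (Z)-dibutylboron enolate 3 (not isolated)
Conditions: Bu2BOTf, i-Pr2NEt, CH2Cl2, −78 to 0 °C; then 2, −78 °C; H2O2, pH 7 buffer, MeOH
Reagents that add atoms: none
Why: Evans syn-aldol through the Z boron enolate and a chair transition state; the (R)-auxiliary sets C17 (R) and a temporary carbinol centre at C8.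

Step 2
Reactants: 4 aldol adduct
Product: 5 (R)-4-benzyl-3-[(2R)-4-(tert-butyldimethylsilyloxy)-2-methyl-3-oxobutanoyl]oxazolidin-2-one
Conditions: SO3·pyridine, DMSO, i-Pr2NEt, CH2Cl2, −10 °C
Reagents that add atoms: none
Why: Parikh–Doering oxidation; the C17 centre of such keto imides resists enolisation because allylic strain holds its C–H bond in the imide plane.

Step 3
Reactants: 6 prop-2-yn-1-ol
Product: 7 tert-butyl(diphenyl)(prop-2-yn-1-yloxy)silane
Conditions: TBDPSCl, imidazole, CH2Cl2, 0 °C to rt
Reagents that add atoms: tert-butyl(chloro)diphenylsilane, CC(C)(C)[Si](Cl)(c1ccccc1)c1ccccc1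
Why: Standard silylation of a primary alcohol.

Step 4
Reactants: 7 silyl propargyl ether
Product: 9 (E)-tert-butyl[(3-iodoprop-2-en-1-yl)oxy]diphenylsilane, via alkenylzirconocene chloride 8 (not isolated)
Conditions: Cp2Zr(H)Cl, THF, rt; then I2, 0 °C
Reagents that add atoms: iodine, II
Why: Hydrozirconation adds Zr–H syn with zirconium at the terminal carbon; iodinolysis with retention gives the E iodide.

Step 5
Reactants: 9 (E)-alkenyl iodide; 5 keto imide
Product: 11 (R)-4-benzyl-3-[(2R,3R,4E)-3-[(tert-butyldimethylsilyloxy)methyl]-6-(tert-butyldiphenylsilyloxy)-3-hydroxy-2-methylhex-4-enoyl]oxazolidin-2-one, via alkenylmagnesium chloride 10 (not isolated)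
Conditions: 9, i-PrMgCl·LiCl, THF, −20 °C; then 5, MgBr2·OEt2, CH2Cl2, −78 °C
Reagents that add atoms: none
Why: Chelation-controlled 1,2-addition of an alkenyl Grignard reagent (made by iodine–magnesium exchange with retention of geometry): magnesium bridges the ketone and imide carbonyls and the alkenyl group enters anti to the C17 methyl, in the place hydride takes in Zn(BH4)2 reductions of such keto imides, which gives C8 (R). The silyl ether at O9 is a poor ligand, so no five-ring chelate competes.

Step 6
Reactants: 11 tertiary alcohol imide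
Product: 12 (2R,3R,4E)-3-[(tert-butyldimethylsilyloxy)methyl]-6-(tert-butyldiphenylsilyloxy)-3-hydroxy-2-methylhex-4-enoic acid
Conditions: LiOH, H2O2, THF/H2O, 0 °C; Na2SO3; HCl to pH 3
Reagents that add atoms: hydrogen peroxide (as lithium hydroperoxide), OO
Why: Hydroperoxide attacks the exocyclic imide carbonyl selectively; a cold, short reaction limits retro-aldol cleavage of the tertiary aldol.

Step 7
Reactants: 12 (E)-alkenoic acid
Product: 13 (3R,4R,5R)-4-[(tert-butyldimethylsilyloxy)methyl]-5-[(1S)-2-(tert-butyldiphenylsilyloxy)-1-chloroethyl]-4-hydroxy-3-methyloxolan-2-one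
Conditions: vanadium chloroperoxidase from Curvularia inaequalis (vanadate cofactor), KCl, H2O2 (syringe pump), citrate buffer pH 5.0, t-BuOH co-solvent, 25 °C
Reagents that add atoms: potassium chloride, [K+].[Cl-]
Why: Proposed new method: the vanadate cofactor (pentavalent vanadium) forms a peroxo complex with H2O2 that oxidises chloride to enzyme-bound hypochlorite, which delivers electrophilic chlorine to C6 of the E alkene while the C19 carboxylate opens the chloronium-like intermediate at C7 from the opposite face. The closest known reaction types are vanadium haloperoxidase bromolactonisation of pent-4-enoic acids, chloronium-initiated cyclisations by vanadium chloroperoxidases and reagent-based halolactonisation of 3-hydroxyalk-4-enoic acids. The γ-lactone closes in the 5-exo-trig mode (O to C7), preferred over 6-endo attack at C6 because neither alkene carbon stabilises a cation better and the five-ring transition state is less strained. C6 is set relative to C7 by stereospecific anti addition across the E double bond. C7 is set relative to C8 by the conformer in which the C8–O bond lies in the alkene plane, with C17 and its carboxylate on one face and the silyloxymethyl arm on the other; chlorine then enters anti to the tether and the chlorine-bearing branch ends cis to the hydroxyl, as in kinetic halolactonisation of 3-hydroxyalk-4-enoic acids. The step needs facial selectivity, 5-exo regioselectivity and chemoselectivity for the alkene over the phenyl groups on silicon; the first two rest on the allylic tertiary alcohol and the tether length, the third on slow enzymatic supply of the oxidant near pH 5, where the acid is ionised and both silyl ethers are stable.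

Step 8
Reactants: 13 chlorolactone
Product: 14 (3R,4R,5R)-5-[(1S)-2-(tert-butyldiphenylsilyloxy)-1-chloroethyl]-4-hydroxy-4-(hydroxymethyl)-3-methyloxolan-2-one
Conditions: PPTS, MeOH, rt
Reagents that add atoms: none
Why: Acid-catalysed methanolysis removes the primary TBS ether much faster than the primary TBDPS ether; lactone and chloride are inert.

Step 9
Reactants: 14 diol
Product: 15 (2R,3S,4R)-2-[(1S)-2-(tert-butyldiphenylsilyloxy)-1-chloroethyl]-3-hydroxy-4-methyl-5-oxooxolane-3-carbaldehyde
Conditions: SO3·pyridine, DMSO, i-Pr2NEt, CH2Cl2, 0 °C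
Reagents that add atoms: none
Why: Parikh–Doering oxidation of the primary alcohol; it avoids the glycol cleavage that hypervalent iodine oxidants can cause next to the tertiary alcohol, and the aldehyde has no α-hydrogen.

Step 10
Reactants: 6 prop-2-yn-1-ol
Product: 17 (E)-3-iodo-2-methylprop-2-en-1-ol, via alkenylalane 16 (not isolated)
Conditions: Me3Al, Cp2ZrCl2, CH2Cl2, 0 °C to rt; then I2, THF, −30 °C
Reagents that add atoms: trimethylaluminium, C[Al](C)C; iodine, II
Why: Negishi zirconium-catalysed carboalumination adds methyl and aluminium syn, methyl to the internal carbon; iodinolysis with retention gives the E iodide.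

Step 11
Reactants: 15 aldehyde; 17 (E)-iodo alcohol
Product: 18 (3R,4R,5R)-5-[(1S)-2-(tert-butyldiphenylsilyloxy)-1-chloroethyl]-4-[(1S,2E)-1,4-dihydroxy-3-methylbut-2-en-1-yl]-4-hydroxy-3-methyloxolan-2-one
Conditions: CrCl2, NiCl2 (cat.), chiral sulfonamide–oxazoline ligand, Et3N, THF/MeCN, rt
Reagents that add atoms: none
Why: Nozaki–Hiyama–Kishi coupling: divalent chromium with nickel catalysis turns the iodide into an alkenylchromium that adds only to the aldehyde, with retention of the E geometry, and tolerates free hydroxyls and the unactivated chloride. The two faces of 15 differ only by C7 against C17, so C9 (S) is set by the ligand on chromium (reagent control); the ligand enantiomer is chosen for the (9S) alcohol.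

Step 12
Reactants: 18 triol
Product: 19 enal: 18 with C2 oxidised to the aldehyde, side chain (1S,2E)-1-hydroxy-3-methyl-4-oxobut-2-en-1-yl
Conditions: MnO2, CH2Cl2, rt
Reagents that add atoms: none
Why: MnO2 oxidises the primary allylic alcohol; the secondary allylic C9 alcohol is shielded by quaternary C8 and should react much more slowly.

Step 13
Reactants: 19 enal
Product: 20 C9 acetate of 19, side chain (1S,2E)-1-acetoxy-3-methyl-4-oxobut-2-en-1-yl
Conditions: Ac2O, pyridine, DMAP (cat.), CH2Cl2, 0 °C
Reagents that add atoms: acetic anhydride, CC(=O)OC(C)=O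
Why: Acylation of the secondary hydroxyl; the tertiary C8 hydroxyl is too hindered to react. The acetate is the final group at C9.

Step 14
Reactants: 21 (E)-4-methoxybut-3-en-2-one
Product: 23 (E)-1-methoxypent-1-en-3-one, via lithium dienolate 22 (not isolated)
Conditions: LDA, THF, −78 °C; then MeI, −78 to −40 °C
Reagents that add atoms: iodomethane, CI
Why: Kinetic deprotonation of the methyl ketone gives the cross-conjugated enolate, which is C-methylated.

Step 15
Reactants: 20 acetate enal; 23 (E)-1-methoxypent-1-en-3-one
Product: 25 silaketal-tethered trienal: 20 whose O8 carries Si(i-Pr)2–O–C12 of a (1E,3Z)-1-methoxypenta-1,3-dien-3-yl unit, via alkoxysilyl triflate 24 (not isolated)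
Conditions: i-Pr2Si(OTf)2, 2,6-lutidine, CH2Cl2, −40 °C; then 23, Et3N, −40 to 0 °C
Reagents that add atoms: di(propan-2-yl)silanediyl bis(trifluoromethanesulfonate), CC(C)[Si](OS(=O)(=O)C(F)(F)F)(OS(=O)(=O)C(F)(F)F)C(C)C
Why: Silyl triflates silylate hindered tertiary alcohols; the second Si–OTf then enolises the vinylogous ester 23 in the presence of amine (soft enolisation), which gives the Z silyl enol ether with the methyl cis to oxygen.

Step 16
Reactants: 25 tethered trienal
Product: 27 ring A enone aldehyde: 4-formyl-4,6-dimethylcyclohex-2-enone (C12 ketone, C13=C14, C2 aldehyde on C1) bonded through C10 to C9 (9S acetate) of the chlorolactone with C1 C10 C11 as in the target, via bridged silaketal cycloadduct 26 (not isolated)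
Conditions: toluene, BHT (cat.), 90 °C; then HF·pyridine, THF, 0 °C; 1 M HCl, THF, 0 °C
Reagents that add atoms: none
Why: Intramolecular Diels–Alder reaction through a temporary silicon tether (type 2 topology) forms C10–C11 and C1–C14; the donor pattern of the diene and the tether both direct C11 to C10. The bridge from O8 brings the diene to the C8 face of the enal, on the side of H9 and away from the C9 acetate, and only the formyl-exo arrangement is within reach of the tether, so the outside methyl of the Z enol ether ends cis to C9 and C15; this sets C1, C10 and C11. Fluoride removes the silicon bridge and acid eliminates methanol to give the enone.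

Step 17
Reactants: 27 ring A enone aldehyde
Product: 28 C2 allylic alcohol (2S): 27 with the aldehyde converted to CH(OH)–CH=CH2
Conditions: vinyl bromide, CrCl2, NiCl2 (cat.), DMSO/THF, rt
Reagents that add atoms: bromoethene, C=CBr
Why: Nozaki–Hiyama–Kishi vinylation is selective for the aldehyde over the enone, lactone, acetate and unactivated chloride. Felkin–Anh addition with C10, the largest group on C1, anti to the incoming vinyl and the nucleophile passing the C15 methyl should give the (2S) alcohol.

Step 18
Reactants: 28 C2 allylic alcohol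
Product: 29 C2 acetate of 28
Conditions: Ac2O, Et3N, DMAP, CH2Cl2, rt
Reagents that add atoms: acetic anhydride, CC(=O)OC(C)=O
Why: DMAP-catalysed acetylation of the hindered secondary alcohol; the tertiary C8 alcohol stays free.

Step 19
Reactants: 29 enone diacetate
Product: 30 C12 allylic alcohol with the hydroxyl cis to the C20 methyl (C12 epimer of the target configuration)
Conditions: NaBH4, CeCl3·7H2O, MeOH, −78 °C
Reagents that add atoms: none
Why: Luche 1,2-reduction; hydride should enter from the face opposite the C20 methyl, the C9 branch and the C15 methyl, which gives the C12 epimer that the next step inverts.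

Step 20
Reactants: 30 C12-epi allylic alcohol
Product: 31 triacetate (C2 C9 C12 acetates as in the target; C5 TBDPS ether; C8 hydroxyl free)
Conditions: PPh3, DIAD, AcOH, toluene, 0 °C to rt
Reagents that add atoms: acetic acid, CC(=O)O
Why: Mitsunobu reaction: acetate displaces the activated allylic alcohol by SN2 from the open face with inversion, which gives the (12R) acetate; the tertiary C8 alcohol does not react.

Step 21
Reactants: 31 triacetate silyl ether
Product: 32 C5 primary alcohol
Conditions: HF·pyridine, pyridine, THF, 0 °C to rt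
Reagents that add atoms: none
Why: Buffered fluoride cleaves the TBDPS ether without forming an alkoxide, so the chlorohydrin cannot close to an epoxide and the acetates stay in place.

Step 22
Reactants: 32 C5 alcohol
Product: 33 C5 aldehyde (α-chloro aldehyde)
Conditions: Dess–Martin periodinane, NaHCO3, CH2Cl2, 0 °C
Reagents that add atoms: none
Why: Dess–Martin oxidation under buffered conditions; the aldehyde is used at once and cold because C6 is epimerisable and the lactone oxygen is β to the carbonyl.

Step 23
Reactants: 33 C5 aldehyde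
Product: 34 C5 vinyl carbinol (both C5 epimers)
Conditions: CH2=CHMgBr, CeCl3, THF, −78 °C
Reagents that add atoms: vinylmagnesium bromide, C=C[Mg]Br
Why: Organocerium 1,2-addition to an α-chloro aldehyde at low temperature; the reagent is weakly basic and leaves acetates and lactone untouched. The C5 centre is removed in the next step.

Step 24
Reactants: 34 vinyl carbinol
Product: 35 C5 vinyl ketone (C4=CH2 conjugated with the C5 ketone)
Conditions: Dess–Martin periodinane, NaHCO3, CH2Cl2, 0 °C
Reagents that add atoms: none
Why: Dess–Martin oxidation of the allylic alcohol without base, so neither C6 epimerisation nor elimination of the β-acyloxy group is expected.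

Step 25
Reactants: 35 vinyl ketone
Product: 36 diene: C6–C5(=C16H2)–C4H=CH2, with the C2 vinyl group in place
Conditions: Tebbe reagent Cp2Ti(μ-CH2)(μ-Cl)AlMe2, pyridine, THF/toluene, −40 to 0 °C
Reagents that add atoms: Tebbe reagent, C[Al-]1(C)C[Ti](C2C=CC=C2)(C2C=CC=C2)[Cl+]1
Why: Tebbe methylenation by a titanium methylidene through an oxatitanacyclobutane; it is non-basic, so the α-chloro ketone is not enolised, and ketones react faster than acetates and the lactone.

Step 26
Reactants: 36 diene
Product: 37 target CNP0076552.1
Conditions: second-generation Hoveyda–Grubbs catalyst, toluene (high dilution), 80 °C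
Reagents that add atoms: none
Why: Ring-closing metathesis between the C3 vinyl group and the monosubstituted end of the butadiene forms C3=C4; the Z alkene is the less strained isomer in a ten-membered ring, and the 1,1-disubstituted C5=C16 and the ring A alkene are too hindered to take part. Ruthenium carbenes tolerate the allylic chloride.

## Compound list

1 | (R)-4-benzyl-3-propionyloxazolidin-2-one | CCC(=O)N1[C@H](Cc2ccccc2)COC1=O | starting material
2 | (tert-butyldimethylsilyloxy)acetaldehyde | CC(C)(C)[Si](C)(C)OCC=O | starting material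
3 | (Z)-dibutylboron enolate of 1 | CCCCB(CCCC)O/C(=C\C)N1[C@H](Cc2ccccc2)COC1=O | intermediate
4 | (R)-4-benzyl-3-[(2R,3R)-4-(tert-butyldimethylsilyloxy)-3-hydroxy-2-methylbutanoyl]oxazolidin-2-one | C[C@@H](C(=O)N1[C@H](Cc2ccccc2)COC1=O)[C@@H](O)CO[Si](C)(C)C(C)(C)C | intermediate
5 | (R)-4-benzyl-3-[(2R)-4-(tert-butyldimethylsilyloxy)-2-methyl-3-oxobutanoyl]oxazolidin-2-one | C[C@@H](C(=O)N1[C@H](Cc2ccccc2)COC1=O)C(=O)CO[Si](C)(C)C(C)(C)C | intermediate
6 | prop-2-yn-1-ol | C#CCO | starting material
7 | tert-butyl(diphenyl)(prop-2-yn-1-yloxy)silane | C#CCO[Si](c1ccccc1)(c1ccccc1)C(C)(C)C | intermediate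
8 | (E)-alkenylzirconocene chloride from 7 | Cl[Zr](/C=C/CO[Si](c1ccccc1)(c1ccccc1)C(C)(C)C)(C1C=CC=C1)C1C=CC=C1 | intermediate
9 | (E)-tert-butyl[(3-iodoprop-2-en-1-yl)oxy]diphenylsilane | I/C=C/CO[Si](c1ccccc1)(c1ccccc1)C(C)(C)C | intermediate
10 | (E)-[3-(tert-butyldiphenylsilyloxy)prop-1-en-1-yl]magnesium chloride | Cl[Mg]/C=C/CO[Si](c1ccccc1)(c1ccccc1)C(C)(C)C | intermediate
11 | (R)-4-benzyl-3-[(2R,3R,4E)-3-[(tert-butyldimethylsilyloxy)methyl]-6-(tert-butyldiphenylsilyloxy)-3-hydroxy-2-methylhex-4-enoyl]oxazolidin-2-one | C[C@@H](C(=O)N1[C@H](Cc2ccccc2)COC1=O)[C@@](O)(CO[Si](C)(C)C(C)(C)C)/C=C/CO[Si](c1ccccc1)(c1ccccc1)C(C)(C)C | intermediate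
12 | (2R,3R,4E)-3-[(tert-butyldimethylsilyloxy)methyl]-6-(tert-butyldiphenylsilyloxy)-3-hydroxy-2-methylhex-4-enoic acid | OC(=O)[C@H](C)[C@@](O)(CO[Si](C)(C)C(C)(C)C)/C=C/CO[Si](c1ccccc1)(c1ccccc1)C(C)(C)C | intermediate
13 | (3R,4R,5R)-4-[(tert-butyldimethylsilyloxy)methyl]-5-[(1S)-2-(tert-butyldiphenylsilyloxy)-1-chloroethyl]-4-hydroxy-3-methyloxolan-2-one | CC(C)(C)[Si](C)(C)OC[C@]1(O)[C@@H](C)C(=O)O[C@H]1[C@@H](Cl)CO[Si](c1ccccc1)(c1ccccc1)C(C)(C)C | intermediate
14 | (3R,4R,5R)-5-[(1S)-2-(tert-butyldiphenylsilyloxy)-1-chloroethyl]-4-hydroxy-4-(hydroxymethyl)-3-methyloxolan-2-one | OC[C@]1(O)[C@@H](C)C(=O)O[C@H]1[C@@H](Cl)CO[Si](c1ccccc1)(c1ccccc1)C(C)(C)C | intermediate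
15 | (2R,3S,4R)-2-[(1S)-2-(tert-butyldiphenylsilyloxy)-1-chloroethyl]-3-hydroxy-4-methyl-5-oxooxolane-3-carbaldehyde | O=C[C@]1(O)[C@@H](C)C(=O)O[C@H]1[C@@H](Cl)CO[Si](c1ccccc1)(c1ccccc1)C(C)(C)C | intermediate
16 | (E)-alkenylalane from 6 (O- and C-bound dimethylaluminium) | C[Al](C)OC/C(C)=C/[Al](C)C | intermediate
17 | (E)-3-iodo-2-methylprop-2-en-1-ol | OC/C(C)=C/I | intermediate
18 | (9S) triol: lactone with C8 hydroxyl and (1S,2E)-1,4-dihydroxy-3-methylbut-2-en-1-yl chain on C8 | CC(C)(C)[Si](c1ccccc1)(c1ccccc1)OC[C@H](Cl)[C@@H]1OC(=O)[C@H](C)[C@@]1(O)[C@@H](O)/C=C(\C)CO | intermediate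
19 | (9S) hydroxy enal (C2 aldehyde; C10=C1 E) | CC(C)(C)[Si](c1ccccc1)(c1ccccc1)OC[C@H](Cl)[C@@H]1OC(=O)[C@H](C)[C@@]1(O)[C@@H](O)/C=C(\C)C=O | intermediate
20 | (9S) acetoxy enal | CC(C)(C)[Si](c1ccccc1)(c1ccccc1)OC[C@H](Cl)[C@@H]1OC(=O)[C@H](C)[C@@]1(O)[C@@H](OC(C)=O)/C=C(\C)C=O | intermediate
21 | (E)-4-methoxybut-3-en-2-one | CO/C=C/C(C)=O | starting material
22 | lithium dienolate of 21 | [Li]OC(=C)/C=C/OC | intermediate
23 | (E)-1-methoxypent-1-en-3-one | CCC(=O)/C=C/OC | intermediate
24 | O8 diisopropylsilyl triflate of 20 | CC(C)(C)[Si](c1ccccc1)(c1ccccc1)OC[C@H](Cl)[C@@H]1OC(=O)[C@H](C)[C@@]1(O[Si](C(C)C)(C(C)C)OS(=O)(=O)C(F)(F)F)[C@@H](OC(C)=O)/C=C(\C)C=O | intermediate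
25 | O8 silaketal-tethered trienal with (1E,3Z)-1-methoxypenta-1,3-dien-3-yloxy unit | CC(C)(C)[Si](c1ccccc1)(c1ccccc1)OC[C@H](Cl)[C@@H]1OC(=O)[C@H](C)[C@@]1(O[Si](C(C)C)(C(C)C)O/C(=C\C)/C=C/OC)[C@@H](OC(C)=O)/C=C(\C)C=O | intermediate
26 | bridged silaketal cycloadduct (C12=C13 silyl enol ether; C14 methoxy) | CC(C)(C)[Si](c1ccccc1)(c1ccccc1)OC[C@H](Cl)[C@@H]1OC(=O)[C@H](C)[C@]12O[Si](C(C)C)(C(C)C)OC3=C[C@@H](OC)[C@](C)(C=O)[C@H]([C@H]3C)[C@@H]2OC(C)=O | intermediate
27 | ring A enone aldehyde (C12 ketone; C2 aldehyde; 9S acetate) | CC(C)(C)[Si](c1ccccc1)(c1ccccc1)OC[C@H](Cl)[C@@H]1OC(=O)[C@H](C)[C@@]1(O)[C@@H](OC(C)=O)[C@H]2[C@@H](C)C(=O)C=C[C@]2(C)C=O | intermediate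
28 | (2S) C2 vinyl carbinol | CC(C)(C)[Si](c1ccccc1)(c1ccccc1)OC[C@H](Cl)[C@@H]1OC(=O)[C@H](C)[C@@]1(O)[C@@H](OC(C)=O)[C@H]2[C@@H](C)C(=O)C=C[C@]2(C)[C@@H](O)C=C | intermediate
29 | C2,C9 diacetate enone | CC(C)(C)[Si](c1ccccc1)(c1ccccc1)OC[C@H](Cl)[C@@H]1OC(=O)[C@H](C)[C@@]1(O)[C@@H](OC(C)=O)[C@H]2[C@@H](C)C(=O)C=C[C@]2(C)[C@@H](OC(C)=O)C=C | intermediate
30 | C12-epi allylic alcohol (hydroxyl cis to C20) | CC(C)(C)[Si](c1ccccc1)(c1ccccc1)OC[C@H](Cl)[C@@H]1OC(=O)[C@H](C)[C@@]1(O)[C@@H](OC(C)=O)[C@H]2[C@@H](C)[C@@H](O)C=C[C@]2(C)[C@@H](OC(C)=O)C=C | intermediate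
31 | triacetate with C5 TBDPS ether | CC(C)(C)[Si](c1ccccc1)(c1ccccc1)OC[C@H](Cl)[C@@H]1OC(=O)[C@H](C)[C@@]1(O)[C@@H](OC(C)=O)[C@H]2[C@@H](C)[C@H](OC(C)=O)C=C[C@]2(C)[C@@H](OC(C)=O)C=C | intermediate
32 | triacetate C5 alcohol | OC[C@H](Cl)[C@@H]1OC(=O)[C@H](C)[C@@]1(O)[C@@H](OC(C)=O)[C@H]2[C@@H](C)[C@H](OC(C)=O)C=C[C@]2(C)[C@@H](OC(C)=O)C=C | intermediate
33 | triacetate C5 aldehyde | O=C[C@H](Cl)[C@@H]1OC(=O)[C@H](C)[C@@]1(O)[C@@H](OC(C)=O)[C@H]2[C@@H](C)[C@H](OC(C)=O)C=C[C@]2(C)[C@@H](OC(C)=O)C=C | intermediate
34 | C5 vinyl carbinol (C5 epimers) | C=CC(O)[C@H](Cl)[C@@H]1OC(=O)[C@H](C)[C@@]1(O)[C@@H](OC(C)=O)[C@H]2[C@@H](C)[C@H](OC(C)=O)C=C[C@]2(C)[C@@H](OC(C)=O)C=C | intermediate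
35 | C5 vinyl ketone | C=CC(=O)[C@H](Cl)[C@@H]1OC(=O)[C@H](C)[C@@]1(O)[C@@H](OC(C)=O)[C@H]2[C@@H](C)[C@H](OC(C)=O)C=C[C@]2(C)[C@@H](OC(C)=O)C=C | intermediate
36 | seco diene (2-substituted buta-1,3-diene at C5; vinyl on C2) | C=CC(=C)[C@H](Cl)[C@@H]1OC(=O)[C@H](C)[C@@]1(O)[C@@H](OC(C)=O)[C@H]2[C@@H](C)[C@H](OC(C)=O)C=C[C@]2(C)[C@@H](OC(C)=O)C=C | intermediate
37 | CNP0076552.1, (1S,2S,6S,7R,8R,9S,10S,11R,12R,17R) | C=C1/C=C\[C@H](OC(C)=O)[C@@]2(C)C=C[C@@H](OC(C)=O)[C@H](C)[C@@H]2[C@H](OC(C)=O)[C@]2(O)[C@@H](C)C(=O)O[C@H]2[C@H]1Cl | target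

## Step count and least certain steps

Total: 26 steps. Longest linear sequence: 22 steps (steps 1, 2, 5 to 9, 11 to 13, 15 to 26).

Step 7 (key step, proposed new method). The most likely failure is chlorination without enough facial control at the alkene relative to C8, which gives the C6/C7 diastereomeric pair. Capture of the chloronium by water instead of the carboxylate, and slow turnover of the lipophilic acid in buffer, are the other risks. The fallback uses known chemistry and sets out from 11. Hydroxyl-directed epoxidation (VO(acac)2, t-BuOOH, CH2Cl2) gives the epoxy imide F1. Chelation-directed opening with chloride at C6, the carbon remote from the carbinol (Ti(OiPr)4, NH4Cl), with inversion gives the chlorohydrin imide F2. Its C7 hydroxyl then displaces the auxiliary (DMAP, CH2Cl2) to close the lactone and return to the route at 13. Epoxidation followed by opening gives the same net anti addition across the E alkene; the epoxide diastereomers would be separated at F1.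

Step 16. The tethered cycloaddition may be slower than loss of the labile silyl dienol ether, or the diene may leak to the acetate face. The silaketal on the crowded tertiary hydroxyl (step 15) may also form poorly. The fallback moves the tether to O9 in the C9-epimeric series, where the tether and the open face agree, and then corrects C9. It sets out from 15. The coupling of step 11 with the enantiomeric ligand gives the (9R) triol F3, and MnO2 gives the (9R) hydroxy enal F4. The dienyloxysilyl triflate F5, made from i-Pr2Si(OTf)2, 23 and Et3N, silylates the secondary hydroxyl of F4 to the O9-tethered trienal F6. Heating gives the bridged cycloadduct F7, and HF·pyridine followed by dilute HCl gives the (9R) hydroxy enone aldehyde F8. Dess–Martin oxidation gives the C9 ketone F9. Hydroxyl-directed reduction with Me4NBH(OAc)3 should deliver hydride anti to C1 (Felkin–Anh control from C10, with H10 turned toward C8) and give the (9S) alcohol F10. Acetylation returns to the route at 27.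

Step 26. Initiation at the C3 vinyl group, next to an acetate and quaternary C1, may be slow, and the catalyst may rest as an unreactive vinylcarbene on the diene, which would lead to oligomers. The fallback changes the order of events and sets out from 35. Ring-closing metathesis of the vinyl ketone, an electron-poor partner that does not dimerise, gives the macrocyclic Z enone F11. Tebbe methylenation of the C5 ketone then gives 37 directly.

Step 5. The basic alkenylmagnesium reagent may enolise the ketone at C9 instead of adding, and chelation control may erode in the presence of THF. The fallback sets out from 5 and 7. Deprotonation of 7 (n-BuLi) gives the lithium acetylide F12, which is added with CeCl3 to 5 to give the propargylic alcohol imide F13; the acetylide is less basic towards the ketone and small enough to respect the chelate. Ruthenium-catalysed trans-hydrogenation ([Cp*Ru(MeCN)3]PF6, H2, CH2Cl2) then gives the E alkene and returns to the route at 11.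

## Further compounds

F1 | step 7 | epoxy imide: 11 with a trans C6–C7 epoxide | C[C@@H](C(=O)N1[C@H](Cc2ccccc2)COC1=O)[C@@](O)(CO[Si](C)(C)C(C)(C)C)[C@H]1O[C@@H]1CO[Si](c1ccccc1)(c1ccccc1)C(C)(C)C
F2 | step 7 | chlorohydrin imide (C7 hydroxyl, C6 chloride) | C[C@@H](C(=O)N1[C@H](Cc2ccccc2)COC1=O)[C@@](O)(CO[Si](C)(C)C(C)(C)C)[C@@H](O)[C@@H](Cl)CO[Si](c1ccccc1)(c1ccccc1)C(C)(C)C
F3 | step 16 | (9R) epimer of triol 18 | CC(C)(C)[Si](c1ccccc1)(c1ccccc1)OC[C@H](Cl)[C@@H]1OC(=O)[C@H](C)[C@@]1(O)[C@H](O)/C=C(\C)CO
F4 | step 16 | (9R) epimer of hydroxy enal 19 | CC(C)(C)[Si](c1ccccc1)(c1ccccc1)OC[C@H](Cl)[C@@H]1OC(=O)[C@H](C)[C@@]1(O)[C@H](O)/C=C(\C)C=O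
F5 | step 16 | [(1E,3Z)-1-methoxypenta-1,3-dien-3-yl]oxydi(propan-2-yl)silyl trifluoromethanesulfonate | FC(F)(F)S(=O)(=O)O[Si](C(C)C)(C(C)C)O/C(=C\C)/C=C/OC
F6 | step 16 | O9 silaketal-tethered trienal (9R) | CC(C)(C)[Si](c1ccccc1)(c1ccccc1)OC[C@H](Cl)[C@@H]1OC(=O)[C@H](C)[C@@]1(O)[C@H](O[Si](C(C)C)(C(C)C)O/C(=C\C)/C=C/OC)/C=C(\C)C=O
F7 | step 16 | O9-bridged silaketal cycloadduct | CC(C)(C)[Si](c1ccccc1)(c1ccccc1)OC[C@H](Cl)[C@@H]1OC(=O)[C@H](C)[C@@]1(O)[C@@H]2O[Si](C(C)C)(C(C)C)OC3=C[C@@H](OC)[C@](C)(C=O)[C@@H]2[C@H]3C
F8 | step 16 | (9R) hydroxy ring A enone aldehyde | CC(C)(C)[Si](c1ccccc1)(c1ccccc1)OC[C@H](Cl)[C@@H]1OC(=O)[C@H](C)[C@@]1(O)[C@H](O)[C@H]2[C@@H](C)C(=O)C=C[C@]2(C)C=O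
F9 | step 16 | C9 ketone of the ring A enone aldehyde | CC(C)(C)[Si](c1ccccc1)(c1ccccc1)OC[C@H](Cl)[C@@H]1OC(=O)[C@H](C)[C@@]1(O)C(=O)[C@H]2[C@@H](C)C(=O)C=C[C@]2(C)C=O
F10 | step 16 | (9S) hydroxy ring A enone aldehyde (27 without the acetyl group) | CC(C)(C)[Si](c1ccccc1)(c1ccccc1)OC[C@H](Cl)[C@@H]1OC(=O)[C@H](C)[C@@]1(O)[C@@H](O)[C@H]2[C@@H](C)C(=O)C=C[C@]2(C)C=O
F11 | step 26 | macrocyclic Z enone (C5 ketone in place of the C5 methylene of 37) | O=C1/C=C\[C@H](OC(C)=O)[C@@]2(C)C=C[C@@H](OC(C)=O)[C@H](C)[C@@H]2[C@H](OC(C)=O)[C@]2(O)[C@@H](C)C(=O)O[C@H]2[C@H]1Cl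
F12 | step 5 | lithium acetylide of 7 | [Li]C#CCO[Si](c1ccccc1)(c1ccccc1)C(C)(C)C
F13 | step 5 | propargylic alcohol imide (alkyne analogue of 11) | C[C@@H](C(=O)N1[C@H](Cc2ccccc2)COC1=O)[C@@](O)(CO[Si](C)(C)C(C)(C)C)C#CCO[Si](c1ccccc1)(c1ccccc1)C(C)(C)C
A1 | alternative 1 | ten-membered hydroxy ketone from the [2,3]-shift | C=C1/C=C\[C@H](O[Si](C)(C)C(C)(C)C)[C@@]2(C)C=C[C@@H](O[Si](C)(C)C(C)(C)C)[C@H](C)[C@@H]2[C@H](O[Si](C)(C)C(C)(C)C)C(=O)[C@@H](O)[C@H]1Cl
A2 | alternative 2 | ring A enone aldehyde with silyloxymethyl on C10 | O=C[C@@]1(C)C=CC(=O)[C@H](C)[C@@H]1CO[Si](C)(C)C(C)(C)C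
A3 | alternative 3 | tricyclic lactone with C5=C6 alkene | C/C1/C=C\[C@H](O[Si](C)(C)C(C)(C)C)[C@@]2(C)C=C[C@@H](O[Si](C)(C)C(C)(C)C)[C@H](C)[C@@H]2[C@H](O[Si](C)(C)C(C)(C)C)[C@]2(O)[C@@H](C)C(=O)O[C@H]2/C=1
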